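Everything rests on disconnecting ring B at C4, the lone benzylic CH2 that lies between C4a of ring A and C3, a carbon that carries a carboxyl-level substituent. C4 is therefore supplied by carbon monoxide: one palladium-catalysed carbonylative cyclisation inserts CO into the C4a–I bond and lets a malonate carbon at C3 capture the aroylpalladium, which forms C4a–C4 and C4–C3 and closes ring B as a 4-oxo-3,3-diester. The precursor is an acyclic dimethyl malonate whose chain already holds C2 (benzyloxymethyl) and C1 (O-benzyl guaiacyl ring C and the iodinated, O-silylated ring A) in the target configuration.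

Key step: step 7

Numbering used for all tetralins: C1 carries ring C, C2 and C3 carry the two CH2O carbons, C4 is the benzylic carbon next to C4a, and ring A (C4a–C8a) has OMe at C5 and C6 and oxygen at C7.

Assumption: the sense of induction of the chiral diene in step 4 and of the imidazolidinone in step 5 is assigned from the accepted catalyst models; should a first run show the opposite sense at C1 or C2, the antipodal ligand or amine is taken and nothing else changes.

Step 1
Reactants: 1 3-hydroxy-4,5-dimethoxybenzaldehyde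
Product: 2 3,4-dimethoxy-5-(triisopropylsilyloxy)benzaldehyde
Conditions: i-Pr3SiCl (1.2 equiv), imidazole (2.5 equiv), DMF, rt
Reagents that add atoms: chlorotriisopropylsilane, CC(C)[Si](Cl)(C(C)C)C(C)C
Why: Silylation of the only free phenol with a chlorosilane and imidazole is routine, and the bulky triisopropylsilyl ether should survive all later base, acid and hydride steps while shielding the ring position next to it for step 2.

Step 2
Reactants: 2 3,4-dimethoxy-5-(triisopropylsilyloxy)benzaldehyde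
Product: 3 2-iodo-3,4-dimethoxy-5-(triisopropylsilyloxy)benzaldehyde
Conditions: I2 (1.1 equiv), CF3CO2Ag (1.1 equiv), CH2Cl2, 0 °C to rt, dark
Reagents that add atoms: iodine, [I][I]
Why: Electrophilic aromatic iodination with silver-activated iodine: the two free ring positions are electronically alike (each ortho to one oxygen and para to the other), so the triisopropylsilyloxy group is expected to block position 6 and send iodine to position 2, between the formyl-bearing carbon and the C3 methoxy group, which is the future C4a.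

Step 3
Reactants: 3 2-iodo-3,4-dimethoxy-5-(triisopropylsilyloxy)benzaldehyde; 4 (triphenylphosphoranylidene)acetaldehyde
Product: 5 (E)-3-[2-iodo-3,4-dimethoxy-5-(triisopropylsilyloxy)phenyl]prop-2-enal
Conditions: 4 (1.3 equiv), toluene, 90 °C
Reagents that add atoms: (triphenylphosphoranylidene)acetaldehyde (compound 4), O=CC=P(c1ccccc1)(c1ccccc1)c1ccccc1
Why: Wittig olefination with the stabilised formylmethylene ylide should give the (E)-enal, the ortho iodine raising the electrophilicity of the otherwise electron-rich aldehyde.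

Step 4
Reactants: 5 (E)-3-[2-iodo-3,4-dimethoxy-5-(triisopropylsilyloxy)phenyl]prop-2-enal; 6 4-benzyloxy-3-methoxyphenylboronic acid
Product: 7 (3R)-3-(4-benzyloxy-3-methoxyphenyl)-3-[2-iodo-3,4-dimethoxy-5-(triisopropylsilyloxy)phenyl]propanal
Conditions: 6 (2 equiv), [RhCl(C2H4)2]2 (2.5 mol%), (1S,4S)-2,5-diphenylbicyclo[2.2.2]octa-2,5-diene (5.5 mol%), aq. KOH (0.2 equiv), 1,4-dioxane/H2O 10:1, 30 °C
Reagents that add atoms: 4-benzyloxy-3-methoxyphenylboronic acid (compound 6), COc1cc(B(O)O)ccc1OCc1ccccc1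
Why: Rhodium/chiral-diene catalysed asymmetric 1,4-addition of an arylboronic acid to an enal (Hayashi–Miyaura reaction): the arylrhodium formed by transmetalation is directed by the C2-symmetric diene onto the Si face of the β-carbon (iodoaryl > C-α > H), which sets C1 as R, while the diene ligand disfavours 1,2-addition and monovalent rhodium should leave the aryl iodide untouched at 30 °C.

Step 5
Reactants: 7 (3R)-3-(4-benzyloxy-3-methoxyphenyl)-3-[2-iodo-3,4-dimethoxy-5-(triisopropylsilyloxy)phenyl]propanal; 8 dimethyl bromomalonate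
Product: 9 dimethyl 2-[(2S,3R)-3-(4-benzyloxy-3-methoxyphenyl)-3-[2-iodo-3,4-dimethoxy-5-(triisopropylsilyloxy)phenyl]-1-oxopropan-2-yl]malonate
Conditions: 8 (1.5 equiv), (2S,5R)-2-tert-butyl-3,5-dimethylimidazolidin-4-one·CF3SO3H (20 mol%), Ru(bpy)3Cl2 (0.5 mol%), 2,6-lutidine (2 equiv), DMF, blue LED, 23 °C
Reagents that add atoms: dimethyl bromomalonate (compound 8), COC(=O)C(Br)C(=O)OC
Why: Photoredox organocatalytic α-alkylation of an aldehyde: the (E)-enamine of 7 traps the electrophilic malonyl radical released from 8 by the reduced ruthenium photocatalyst on its Re face, the Si face being covered by the C5 methyl group of the (2S,5R)-amine, so C2 is set as S under catalyst control (any minor C2 epimer remaining separable at 9 or 10) before oxidation of the α-amino radical and hydrolysis release 9.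

Step 6
Reactants: 9 dimethyl 2-[(2S,3R)-3-(4-benzyloxy-3-methoxyphenyl)-3-[2-iodo-3,4-dimethoxy-5-(triisopropylsilyloxy)phenyl]-1-oxopropan-2-yl]malonate
Product: 10 dimethyl 2-[(2S,3R)-1-benzyloxy-3-(4-benzyloxy-3-methoxyphenyl)-3-[2-iodo-3,4-dimethoxy-5-(triisopropylsilyloxy)phenyl]propan-2-yl]malonate
Conditions: BnOSiMe3 (2 equiv), Et3SiH (2 equiv), Me3SiOTf (10 mol%), CH2Cl2, −78 to −40 °C
Reagents that add atoms: benzyloxytrimethylsilane, C[Si](C)(C)OCc1ccccc1
Why: Silyl-triflate catalysed reductive etherification: aldehyde and benzyl silyl ether give an O-benzyl oxocarbenium ion that Et3SiH reduces at low temperature, so the primary alcohol never appears free and cannot lactonise onto the malonate, and the C2 hydrogen is not expected to epimerise.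

Step 7
Reactants: 10 dimethyl 2-[(2S,3R)-1-benzyloxy-3-(4-benzyloxy-3-methoxyphenyl)-3-[2-iodo-3,4-dimethoxy-5-(triisopropylsilyloxy)phenyl]propan-2-yl]malonate; 11 carbon monoxide
Product: 13 dimethyl (1R,2S)-2-(benzyloxymethyl)-1-(4-benzyloxy-3-methoxyphenyl)-5,6-dimethoxy-4-oxo-7-(triisopropylsilyloxy)-1,2-dihydronaphthalene-3,3(4H)-dicarboxylate, via sodium malonate enolate 12 (not isolated)
Conditions: NaH (1.05 equiv), THF, 0 °C to rt; then Pd(PPh3)4 (10 mol%), CO (1 atm), THF (0.02 M), 65 °C
Reagents that add atoms: carbon monoxide (compound 11), [C-]#[O+]; sodium hydride, [Na+].[H-] (sodium of intermediate 12 only)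
Why: Zerovalent palladium inserts into the hindered C4a–I bond, CO migrates in to give the aroylpalladium iodide, and the pre-formed sodium malonate carbon C3 attacks the acyl carbon (or binds palladium and reductively eliminates), which forms C4a–C4 and C4–C3 and returns zerovalent palladium. The closest known reaction type is the palladium-catalysed carbonylative cyclisation of aryl iodides that carry a tethered malonate, an intramolecular capture of an acylpalladium by a soft carbon enolate. Ring B closes in a 6-exo-trig mode, the C3 carbanion attacking the acyl carbon whose oxygen stays outside the new six-membered ring. No stereocentre is created, since C3 becomes quaternary with two identical ester groups, and C1 and C2 lie outside the reacting atoms and are not acidic toward NaH. The step needs C- over O-acylation and CO uptake ahead of direct arylation or hydrodeiodination: O-acylation would require an eight-membered enol lactone, direct C3–C4a coupling is slow with PPh3 under CO, and full deprotonation with one equivalent of NaH in dilute THF leaves no other nucleophile or hydride source for the acylpalladium. The product is a β-keto diester without an α-hydrogen and no alkoxide is released, so the ring closure should not revert.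

Step 8
Reactants: 13 dimethyl (1R,2S)-2-(benzyloxymethyl)-1-(4-benzyloxy-3-methoxyphenyl)-5,6-dimethoxy-4-oxo-7-(triisopropylsilyloxy)-1,2-dihydronaphthalene-3,3(4H)-dicarboxylate
Product: 14 methyl (1R,2S,3R)-2-(benzyloxymethyl)-1-(4-benzyloxy-3-methoxyphenyl)-5,6-dimethoxy-4-oxo-7-(triisopropylsilyloxy)-1,2,3,4-tetrahydronaphthalene-3-carboxylate
Conditions: LiCl (3 equiv), H2O (2 equiv), DMSO, 120 °C
Reagents that add atoms: none
Why: Krapcho dealkoxycarbonylation: chloride demethylates one ester of the ketone-activated gem-diester, the carboxylate loses CO2 to the enolate of the β-keto ester, and protonation at C3, which stays enolisable between ketone and ester, should settle the ester trans to the C2 benzyloxymethyl group (3R) under thermodynamic control.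

Step 9
Reactants: 14 methyl (1R,2S,3R)-2-(benzyloxymethyl)-1-(4-benzyloxy-3-methoxyphenyl)-5,6-dimethoxy-4-oxo-7-(triisopropylsilyloxy)-1,2,3,4-tetrahydronaphthalene-3-carboxylate
Product: 16 methyl (1R,2S,3S)-2-(benzyloxymethyl)-1-(4-benzyloxy-3-methoxyphenyl)-5,6-dimethoxy-7-(triisopropylsilyloxy)-1,2,3,4-tetrahydronaphthalene-3-carboxylate, via C4 alcohol 15 (not isolated)
Conditions: NaBH4 (1.5 equiv), MeOH/THF, 0 °C; aqueous work-up; then Et3SiH (5 equiv), CF3CO2H (10 equiv), CH2Cl2, 0 °C
Reagents that add atoms: none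
Why: Borohydride reduction of the aryl ketone followed by ionic hydrogenation of the benzylic alcohol: the C4 cation, stabilised by the para C7 silyloxy and ortho C5 methoxy groups, is captured by Et3SiH as in the deoxygenation of aldol-type β-hydroxy esters of electron-rich arenes, and since C3 remains α to the ester a cis contaminant can still be equilibrated with methoxide before step 10.

Step 10
Reactants: 16 methyl (1R,2S,3S)-2-(benzyloxymethyl)-1-(4-benzyloxy-3-methoxyphenyl)-5,6-dimethoxy-7-(triisopropylsilyloxy)-1,2,3,4-tetrahydronaphthalene-3-carboxylate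
Product: 17 [(1R,2S,3S)-2-(benzyloxymethyl)-1-(4-benzyloxy-3-methoxyphenyl)-5,6-dimethoxy-7-(triisopropylsilyloxy)-1,2,3,4-tetrahydronaphthalen-3-yl]methanol
Conditions: LiAlH4 (2 equiv), THF, 0 °C
Reagents that add atoms: none
Why: LiAlH4 reduction of the methyl ester to the primary alcohol should fix C3, which is no longer enolisable, without touching the benzyl ethers or the aryl silyl ether.

Step 11
Reactants: 17 [(1R,2S,3S)-2-(benzyloxymethyl)-1-(4-benzyloxy-3-methoxyphenyl)-5,6-dimethoxy-7-(triisopropylsilyloxy)-1,2,3,4-tetrahydronaphthalen-3-yl]methanol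
Product: 19 (1R,2S,3S)-1-(4-hydroxy-3-methoxyphenyl)-2,3-bis(hydroxymethyl)-5,6-dimethoxy-1,2,3,4-tetrahydronaphthalen-7-ol, via phenol 18 (not isolated)
Conditions: Bu4NF (1.2 equiv), THF, 0 °C; aqueous NH4Cl work-up; then H2 (1 atm), Pd/C (10% palladium on carbon), EtOAc/MeOH, rt
Reagents that add atoms: none
Why: Fluoride cleaves the aryl silyl ether and heterogeneous palladium-catalysed hydrogenolysis then removes both benzyl ethers, conditions that should leave the three stereocentres and the doubly benzylic C1–H bond unchanged.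

Compound list
1 | 3-hydroxy-4,5-dimethoxybenzaldehyde | COc1cc(C=O)cc(O)c1OC | starting material
2 | 3,4-dimethoxy-5-(triisopropylsilyloxy)benzaldehyde | COc1cc(C=O)cc(O[Si](C(C)C)(C(C)C)C(C)C)c1OC | intermediate
3 | 2-iodo-3,4-dimethoxy-5-(triisopropylsilyloxy)benzaldehyde | O=Cc1cc(O[Si](C(C)C)(C(C)C)C(C)C)c(OC)c(OC)c1I | intermediate
4 | (triphenylphosphoranylidene)acetaldehyde | O=CC=P(c1ccccc1)(c1ccccc1)c1ccccc1 | starting material
5 | (E)-3-[2-iodo-3,4-dimethoxy-5-(triisopropylsilyloxy)phenyl]prop-2-enal | O=C/C=C/c1cc(O[Si](C(C)C)(C(C)C)C(C)C)c(OC)c(OC)c1I | intermediate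
6 | 4-benzyloxy-3-methoxyphenylboronic acid | COc1cc(B(O)O)ccc1OCc1ccccc1 | starting material
7 | (3R)-3-(4-benzyloxy-3-methoxyphenyl)-3-[2-iodo-3,4-dimethoxy-5-(triisopropylsilyloxy)phenyl]propanal | O=CC[C@H](c1ccc(OCc2ccccc2)c(OC)c1)c1cc(O[Si](C(C)C)(C(C)C)C(C)C)c(OC)c(OC)c1I | intermediate
8 | dimethyl bromomalonate | COC(=O)C(Br)C(=O)OC | starting material
9 | dimethyl 2-[(2S,3R)-3-(4-benzyloxy-3-methoxyphenyl)-3-[2-iodo-3,4-dimethoxy-5-(triisopropylsilyloxy)phenyl]-1-oxopropan-2-yl]malonate | COC(=O)C(C(=O)OC)[C@@H](C=O)[C@H](c1ccc(OCc2ccccc2)c(OC)c1)c1cc(O[Si](C(C)C)(C(C)C)C(C)C)c(OC)c(OC)c1I | intermediate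
10 | dimethyl 2-[(2S,3R)-1-benzyloxy-3-(4-benzyloxy-3-methoxyphenyl)-3-[2-iodo-3,4-dimethoxy-5-(triisopropylsilyloxy)phenyl]propan-2-yl]malonate (key-step precursor) | COC(=O)C(C(=O)OC)[C@@H](COCc1ccccc1)[C@H](c1ccc(OCc2ccccc2)c(OC)c1)c1cc(O[Si](C(C)C)(C(C)C)C(C)C)c(OC)c(OC)c1I | intermediate
11 | carbon monoxide | [C-]#[O+] | starting material
12 | sodium enolate of malonate 10 | [Na+].COC(=O)[C-](C(=O)OC)[C@@H](COCc1ccccc1)[C@H](c1ccc(OCc2ccccc2)c(OC)c1)c1cc(O[Si](C(C)C)(C(C)C)C(C)C)c(OC)c(OC)c1I | intermediate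
13 | dimethyl (1R,2S)-2-(benzyloxymethyl)-1-(4-benzyloxy-3-methoxyphenyl)-5,6-dimethoxy-4-oxo-7-(triisopropylsilyloxy)-1,2-dihydronaphthalene-3,3(4H)-dicarboxylate (key-step product) | COc1cc([C@@H]2c3cc(O[Si](C(C)C)(C(C)C)C(C)C)c(OC)c(OC)c3C(=O)C(C(=O)OC)(C(=O)OC)[C@H]2COCc2ccccc2)ccc1OCc1ccccc1 | intermediate
14 | methyl (1R,2S,3R)-2-(benzyloxymethyl)-1-(4-benzyloxy-3-methoxyphenyl)-5,6-dimethoxy-4-oxo-7-(triisopropylsilyloxy)-1,2,3,4-tetrahydronaphthalene-3-carboxylate (keto form; in equilibrium with its enol) | COc1cc([C@@H]2c3cc(O[Si](C(C)C)(C(C)C)C(C)C)c(OC)c(OC)c3C(=O)[C@H](C(=O)OC)[C@H]2COCc2ccccc2)ccc1OCc1ccccc1 | intermediate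
15 | methyl (1R,2S,3R)-2-(benzyloxymethyl)-1-(4-benzyloxy-3-methoxyphenyl)-4-hydroxy-5,6-dimethoxy-7-(triisopropylsilyloxy)-1,2,3,4-tetrahydronaphthalene-3-carboxylate (both C4 epimers) | COc1cc([C@@H]2c3cc(O[Si](C(C)C)(C(C)C)C(C)C)c(OC)c(OC)c3C(O)[C@H](C(=O)OC)[C@H]2COCc2ccccc2)ccc1OCc1ccccc1 | intermediate
16 | methyl (1R,2S,3S)-2-(benzyloxymethyl)-1-(4-benzyloxy-3-methoxyphenyl)-5,6-dimethoxy-7-(triisopropylsilyloxy)-1,2,3,4-tetrahydronaphthalene-3-carboxylate | COc1cc([C@@H]2c3cc(O[Si](C(C)C)(C(C)C)C(C)C)c(OC)c(OC)c3C[C@H](C(=O)OC)[C@H]2COCc2ccccc2)ccc1OCc1ccccc1 | intermediate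
17 | [(1R,2S,3S)-2-(benzyloxymethyl)-1-(4-benzyloxy-3-methoxyphenyl)-5,6-dimethoxy-7-(triisopropylsilyloxy)-1,2,3,4-tetrahydronaphthalen-3-yl]methanol | COc1cc([C@@H]2c3cc(O[Si](C(C)C)(C(C)C)C(C)C)c(OC)c(OC)c3C[C@H](CO)[C@H]2COCc2ccccc2)ccc1OCc1ccccc1 | intermediate
18 | (1R,2S,3S)-2-(benzyloxymethyl)-1-(4-benzyloxy-3-methoxyphenyl)-3-(hydroxymethyl)-5,6-dimethoxy-1,2,3,4-tetrahydronaphthalen-7-ol | COc1cc([C@@H]2c3cc(O)c(OC)c(OC)c3C[C@H](CO)[C@H]2COCc2ccccc2)ccc1OCc1ccccc1 | intermediate
19 | (1R,2S,3S)-1-(4-hydroxy-3-methoxyphenyl)-2,3-bis(hydroxymethyl)-5,6-dimethoxy-1,2,3,4-tetrahydronaphthalen-7-ol (CNP0197710.1) | COc1cc([C@@H]2c3cc(O)c(OC)c(OC)c3C[C@H](CO)[C@H]2CO)ccc1O | target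

Total step count: 11
Longest linear sequence: 11 steps (1 to 19); compounds 4, 6, 8 and 11 are bought.

Steps most likely to fail

1. Step 7. Oxidative addition into the doubly ortho-substituted, electron-rich C4a–I bond is slow and the resulting aroylpalladium is crowded, so hydrodeiodination or capture by an adventitious nucleophile may outrun attack of the malonate carbon. The fallback sets out from 10 and forms the same two bonds from CO in separate operations.
   - Krapcho demethoxycarbonylation (LiCl, H2O, DMSO, 150 °C) would give the monoester methyl (3R,4R)-3-(benzyloxymethyl)-4-(4-benzyloxy-3-methoxyphenyl)-4-[2-iodo-3,4-dimethoxy-5-(triisopropylsilyloxy)phenyl]butanoate F1.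
   - Palladium-catalysed methoxycarbonylation of the iodide (PdCl2(PPh3)2, CO 1 atm, MeOH, Et3N, DMF, 80 °C), in which methanol in large excess takes the place of the internal carbon nucleophile, would give the aryl ester methyl 6-[(1R,2R)-2-(benzyloxymethyl)-1-(4-benzyloxy-3-methoxyphenyl)-4-methoxy-4-oxobutyl]-2,3-dimethoxy-4-(triisopropylsilyloxy)benzoate F2.
   - Dieckmann condensation of the C3 ester enolate onto the benzoate (KOt-Bu, THF, 0 °C, then aqueous NH4Cl), driven by deprotonation of the β-keto ester, comes back to the route at 14.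

2. Step 4. The bulky ortho-iodinated β-aryl group slows insertion of the enal into the aryl–rhodium bond, so protodeboronation of 6 and 1,2-addition to the formyl group may compete, and a lowered enantiomer ratio at C1 cannot be repaired later. The fallback sets out from 3 and changes the acceptor class.
   - Horner–Wadsworth–Emmons olefination (trimethyl phosphonoacetate, NaH, THF, 0 °C) would give methyl (E)-3-[2-iodo-3,4-dimethoxy-5-(triisopropylsilyloxy)phenyl]prop-2-enoate F3.
   - Rhodium/diene arylation with 6 on this enoate, which offers no 1,2-pathway and tolerates 50 °C, would give methyl (3R)-3-(4-benzyloxy-3-methoxyphenyl)-3-[2-iodo-3,4-dimethoxy-5-(triisopropylsilyloxy)phenyl]propanoate F4.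
   - Partial reduction with i-Bu2AlH (1.1 equiv, CH2Cl2, −78 °C) comes back to the route at 7.

3. Step 9. The C4 cation may lose the acidic C3 proton instead of taking hydride, which would give the conjugated dihydronaphthalene ester and erode the C3 configuration. The fallback sets out from 14 and removes the C4 oxygen without a cation next to an enolisable ester.
   - NaBH4 as in step 9, with 15 now isolated, then LiAlH4 (THF, 0 °C) would give the diol (1R,2S,3S)-2-(benzyloxymethyl)-1-(4-benzyloxy-3-methoxyphenyl)-3-(hydroxymethyl)-5,6-dimethoxy-7-(triisopropylsilyloxy)-1,2,3,4-tetrahydronaphthalen-4-ol F5.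
   - Bu4NF (THF, 0 °C) would give the phenol (1R,2S,3S)-2-(benzyloxymethyl)-1-(4-benzyloxy-3-methoxyphenyl)-3-(hydroxymethyl)-5,6-dimethoxy-1,2,3,4-tetrahydronaphthalene-4,7-diol F6.
   - Hydrogenolysis (H2, Pd/C, AcOH/EtOAc) would cut the C4–O bond, benzylic and para to the free C7 phenol, together with both benzyl ethers, and comes back to the route at 19.

Further compounds
F1 | step 7 | methyl (3R,4R)-3-(benzyloxymethyl)-4-(4-benzyloxy-3-methoxyphenyl)-4-[2-iodo-3,4-dimethoxy-5-(triisopropylsilyloxy)phenyl]butanoate | COC(=O)C[C@@H](COCc1ccccc1)[C@H](c1ccc(OCc2ccccc2)c(OC)c1)c1cc(O[Si](C(C)C)(C(C)C)C(C)C)c(OC)c(OC)c1I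
F2 | step 7 | methyl 6-[(1R,2R)-2-(benzyloxymethyl)-1-(4-benzyloxy-3-methoxyphenyl)-4-methoxy-4-oxobutyl]-2,3-dimethoxy-4-(triisopropylsilyloxy)benzoate | COC(=O)C[C@@H](COCc1ccccc1)[C@H](c1ccc(OCc2ccccc2)c(OC)c1)c1cc(O[Si](C(C)C)(C(C)C)C(C)C)c(OC)c(OC)c1C(=O)OC
F3 | step 4 | methyl (E)-3-[2-iodo-3,4-dimethoxy-5-(triisopropylsilyloxy)phenyl]prop-2-enoate | COC(=O)/C=C/c1cc(O[Si](C(C)C)(C(C)C)C(C)C)c(OC)c(OC)c1I
F4 | step 4 | methyl (3R)-3-(4-benzyloxy-3-methoxyphenyl)-3-[2-iodo-3,4-dimethoxy-5-(triisopropylsilyloxy)phenyl]propanoate | COC(=O)C[C@H](c1ccc(OCc2ccccc2)c(OC)c1)c1cc(O[Si](C(C)C)(C(C)C)C(C)C)c(OC)c(OC)c1I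
F5 | step 9 | (1R,2S,3S)-2-(benzyloxymethyl)-1-(4-benzyloxy-3-methoxyphenyl)-3-(hydroxymethyl)-5,6-dimethoxy-7-(triisopropylsilyloxy)-1,2,3,4-tetrahydronaphthalen-4-ol (both C4 epimers) | COc1cc([C@@H]2c3cc(O[Si](C(C)C)(C(C)C)C(C)C)c(OC)c(OC)c3C(O)[C@H](CO)[C@H]2COCc2ccccc2)ccc1OCc1ccccc1
F6 | step 9 | (1R,2S,3S)-2-(benzyloxymethyl)-1-(4-benzyloxy-3-methoxyphenyl)-3-(hydroxymethyl)-5,6-dimethoxy-1,2,3,4-tetrahydronaphthalene-4,7-diol (both C4 epimers) | COc1cc([C@@H]2c3cc(O)c(OC)c(OC)c3C(O)[C@H](CO)[C@H]2COCc2ccccc2)ccc1OCc1ccccc1
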